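**Strategy.** Everything rests on closing the tetrahydrofuran (O1, C2 aryl, C3 hydroxymethyl, C4 arylmethyl, C5) by joining C5, the ring CH2 on oxygen, to C4. The key step exploits the cis relationship of the C3 hydroxymethyl carbon and the C4 benzylic carbon: both are tied beforehand through a carboxyl bridge into an α,β-unsaturated δ-lactone. Photoredox decarboxylation of a carboxymethyl ether on the C2 oxygen gives an alkoxymethyl radical that adds 5-exo to the lactone β-carbon (C4), closing the ring and setting C4 cis by ring fusion in one operation. The bridge carboxyl is afterwards excised in a decarboxylative nickel coupling that attaches the aryl ring carrying the threo-arylglycerol ether.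

Key step: step 13

Locants used below: tetrahydrofuran O1, C2, C3, C4, C5 as above; C9 is the hydroxymethyl carbon on C3, C7 the benzylic carbon on C4, C10 the temporary carboxyl carbon.

**Aryl iodide fragment (steps 1–5)**

Step 1
Reactants: 1 (S)-4-benzyloxazolidin-2-one; 2 chloroacetyl chloride
Product: 3 (4S)-4-benzyl-3-(chloroacetyl)-1,3-oxazolidin-2-one
Conditions: n-BuLi, THF, −78 °C; then 2, −78 → 0 °C
Reagents that add atoms: none
Why: N-acylation of the lithiated oxazolidinone by the acid chloride (standard imide formation); the auxiliary stereocentre is untouched.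

Step 2
Reactants: 3; 4 4-iodo-2-methoxyphenol
Product: 5 (4S)-4-benzyl-3-[(4-iodo-2-methoxyphenoxy)acetyl]-1,3-oxazolidin-2-one
Conditions: K2CO3, NaI (10 mol%), acetone, rt
Reagents that add atoms: none
Why: Williamson ether synthesis, SN2 displacement at the activated α-halo imide by the phenoxide with Finkelstein catalysis; no stereocentre is formed.

Step 3
Reactants: 5; 6 4-(benzyloxy)-3-methoxybenzaldehyde
Product: 8 (4S)-4-benzyl-3-[(2S,3R)-3-[4-(benzyloxy)-3-methoxyphenyl]-3-hydroxy-2-(4-iodo-2-methoxyphenoxy)propanoyl]-1,3-oxazolidin-2-one, via dibutylboron Z-enolate 7 (not isolated)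
Conditions: Bu2BOTf, iPr2NEt, CH2Cl2, −78 → 0 °C; then 6, −78 → 0 °C; pH 7 buffer, MeOH, H2O2
Reagents that add atoms: none
Why: Evans syn glycolate aldol; the Z-boron enolate reacts through a Zimmerman–Traxler chair on the face away from the auxiliary benzyl group, which should set both stereocentres of the later threo (7R,8R) arylglycerol unit.

Step 4
Reactants: 8
Product: 9 (1R,2R)-1-[4-(benzyloxy)-3-methoxyphenyl]-2-(4-iodo-2-methoxyphenoxy)propane-1,3-diol
Conditions: NaBH4, THF/H2O (4:1), 0 °C → rt
Reagents that add atoms: none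
Why: Borohydride reductive cleavage of the N-acyloxazolidinone to the primary alcohol; both stereocentres and the aryl iodide are unaffected.

Step 5
Reactants: 9
Product: 10 (1R,2R)-1-[4-(benzyloxy)-3-methoxyphenyl]-2-(4-iodo-2-methoxyphenoxy)propane-1,3-diol bis(tert-butyldimethylsilyl) ether
Conditions: TBSOTf, 2,6-lutidine, CH2Cl2, −78 → 0 °C
Reagents that add atoms: tert-butyldimethylsilyl triflate, CC(C)(C)[Si](C)(C)OS(=O)(=O)C(F)(F)F
Why: Silyl ether formation at the primary and the benzylic secondary hydroxyl with the silyl triflate; no stereochemical change.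

**Core (steps 6–14)**

Step 6
Reactants: 1 (S)-4-benzyloxazolidin-2-one; 11 (E)-but-2-enoyl chloride
Product: 12 (4S)-4-benzyl-3-[(2E)-but-2-enoyl]-1,3-oxazolidin-2-one
Conditions: n-BuLi, THF, −78 °C; then 11, −78 → 0 °C
Reagents that add atoms: none
Why: N-acylation of the lithiated oxazolidinone by the acid chloride; the auxiliary stereocentre is untouched.

Step 7
Reactants: 12; 6 4-(benzyloxy)-3-methoxybenzaldehyde
Product: 14 (4S)-4-benzyl-3-[(2S,3S)-3-[4-(benzyloxy)-3-methoxyphenyl]-2-ethenyl-3-hydroxypropanoyl]-1,3-oxazolidin-2-one, via dibutylboron dienolate 13 (not isolated)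
Conditions: Bu2BOTf, Et3N, CH2Cl2, −78 → 0 °C; then 6, −78 → 0 °C; pH 7 buffer, MeOH, H2O2
Reagents that add atoms: none
Why: Evans deconjugative syn aldol of the crotonyl imide; γ-deprotonation gives the Z(O)-dienolate, which reacts at its α-carbon through a Zimmerman–Traxler chair under auxiliary control and should set the later C2 (S) and C3 (R) of the tetrahydrofuran in the syn sense that becomes 2,3-trans.

Step 8
Reactants: 14
Product: 15 (1S,2R)-1-[4-(benzyloxy)-3-methoxyphenyl]-2-ethenylpropane-1,3-diol
Conditions: LiBH4, MeOH (1 equiv), THF, 0 °C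
Reagents that add atoms: none
Why: Borohydride reductive cleavage of the imide to the primary alcohol (C9); the two stereocentres are retained.

Step 9
Reactants: 15; 16 acryloyl chloride
Product: 17 (2R,3S)-3-[4-(benzyloxy)-3-methoxyphenyl]-2-ethenyl-3-hydroxypropyl prop-2-enoate
Conditions: 2,4,6-collidine, CH2Cl2, −78 → −40 °C
Reagents that add atoms: none
Why: Chemoselective O-acylation of the primary hydroxyl over the hindered secondary benzylic one by an acid chloride with a hindered pyridine base at low temperature.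

Step 10
Reactants: 17
Product: 18 (5R)-5-[(S)-[4-(benzyloxy)-3-methoxyphenyl](hydroxy)methyl]-5,6-dihydro-2H-pyran-2-one
Conditions: second-generation Grubbs catalyst RuCl2(=CHPh)(PCy3)(H2IMes) (5 mol%), CH2Cl2 (5 mM), 40 °C
Reagents that add atoms: none
Why: Ring-closing metathesis of the acrylate with the vinyl group should close the unsaturated δ-lactone (C9–O–C10(=O)–C7=C4) with loss of ethene; no stereocentre takes part.

Step 11
Reactants: 18; 19 tert-butyl diazoacetate
Product: 20 tert-butyl 2-{(S)-[4-(benzyloxy)-3-methoxyphenyl][(3R)-6-oxo-3,6-dihydro-2H-pyran-3-yl]methoxy}acetate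
Conditions: Rh2(OAc)4 (1 mol%), 19 (2 equiv, slow addition), CH2Cl2, rt
Reagents that add atoms: none
Why: Rhodium carbenoid O–H insertion places the future C5 on the C2 oxygen under neutral conditions, with retention at the carbinol carbon; the electron-poor lactone alkene should not be cyclopropanated.

Step 12
Reactants: 20
Product: 22 2-{(S)-[4-(benzyloxy)-3-methoxyphenyl][(3R)-6-oxo-3,6-dihydro-2H-pyran-3-yl]methoxy}acetic acid, via trimethylsilyl ester 21 (not isolated)
Conditions: TMSOTf, 2,6-lutidine, CH2Cl2, 0 °C; then pH 4 aqueous work-up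
Reagents that add atoms: none
Why: Silyl triflate-mediated tert-butyl ester cleavage (loss of isobutene to the silyl ester, hydrolysed on work-up) under buffered non-protic conditions chosen to spare the acid-sensitive benzylic ether and the lactone.

Step 13
Reactants: 22
Product: 23 (3S,3aR,7aR)-3-[4-(benzyloxy)-3-methoxyphenyl]tetrahydro-1H-furo[3,4-c]pyran-6(4H)-one (cis-fused tetrahydrofuran–δ-lactone)
Conditions: Ir[dF(CF3)ppy]2(dtbbpy)PF6 (1 mol%), K2HPO4 (1.2 equiv), DMF (0.01 M), 450 nm LEDs, rt, argon
Reagents that add atoms: none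
Why: The excited trivalent iridium photocatalyst oxidises the carboxylate of 22 by single-electron transfer, CO2 is lost, and the nucleophilic alkoxymethyl radical at C5 adds to C4, the β-carbon of the unsaturated lactone; the resulting α-acyl radical at C7 is reduced by the divalent iridium species to the lactone enolate and protonated. The closest known reaction type is the photoredox decarboxylative radical conjugate addition (Giese reaction) of α-alkoxy acids to acrylates, used here intramolecularly. The tetrahydrofuran closes in the 5-exo-trig mode (C5 onto C4, with C7 exocyclic to the new ring). The new stereocentre C4 is controlled by C3: the tether C2–O1–C5 hangs from C3 and can reach the neighbouring C4 only on its own face of the six-membered lactone, so the fusion must be cis and C9 and C7 end up cis on the tetrahydrofuran, while the aryl group on C2 stays trans to C9 as set in step 7. The step needs β- rather than α-attack and oxidation of the carboxylate rather than of the dialkoxyarene; the first is secured by polarity matching and by 5-exo over 6-endo closure, the second by the lower oxidation potential of the α-alkoxy carboxylate.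

Step 14
Reactants: 23
Product: 26 2-[(3R,4R,5S)-5-[4-(benzyloxy)-3-methoxyphenyl]-4-{[(tert-butyldimethylsilyl)oxy]methyl}oxolan-3-yl]acetic acid, via lithium carboxylate 24 (not isolated), via bis-silylated derivative 25 (not isolated)
Conditions: LiOH·H2O, THF/H2O, rt; concentrate; TBSCl, imidazole, DMF, rt; then K2CO3, MeOH/H2O, rt; pH 5 buffer
Reagents that add atoms: lithium hydroxide, [Li+].[OH-]; tert-butyldimethylsilyl chloride, CC(C)(C)[Si](C)(C)Cl
Why: Lactone saponification frees C9–OH and the C10 carboxylate, silylation caps both, and selective methanolysis of the labile silyl ester returns the acid (standard hydroxy-acid protection sequence); no stereocentre is epimerisable.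

**Union and deprotection (steps 15–17)**

Step 15
Reactants: 26; 10
Product: 28 (2S,3R,4R)-2-[4-(benzyloxy)-3-methoxyphenyl]-3-{[(tert-butyldimethylsilyl)oxy]methyl}-4-[4-({(1R,2R)-1-[4-(benzyloxy)-3-methoxyphenyl]-1,3-bis[(tert-butyldimethylsilyl)oxy]propan-2-yl}oxy)-3-methoxybenzyl]oxolane, via N-acyloxyphthalimide 27 (not isolated)
Conditions: N-hydroxyphthalimide, DIC, DMAP (cat.), DMA, rt; then 10, NiBr2(dme) (10 mol%), 4,4′-di-tert-butyl-2,2′-bipyridine (10 mol%), Zn dust, rt
Reagents that add atoms: none
Why: Nickel-catalysed decarboxylative cross-electrophile coupling of the redox-active ester with the aryl iodide (zinc as reductant); loss of CO2 removes C10, and the primary C7 radical is captured by the arylnickel species to form the benzyl–aryl bond away from all stereocentres.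

Step 16
Reactants: 28
Product: 29 (1R,2R)-1-[4-(benzyloxy)-3-methoxyphenyl]-2-[4-({(3R,4R,5S)-5-[4-(benzyloxy)-3-methoxyphenyl]-4-(hydroxymethyl)oxolan-3-yl}methyl)-2-methoxyphenoxy]propane-1,3-diol
Conditions: TBAF, THF, 0 °C → rt
Reagents that add atoms: none
Why: Fluoride-mediated cleavage of the three silyl ethers while the phenols are still benzylated, which avoids quinone methide chemistry.

Step 17
Reactants: 29
Product: 30 CNP0158473.2, the (7R,8R)-threo-guaiacylglycerol 8-O-4′ ether of (2S,3R,4R)-lariciresinol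
Conditions: H2 (1 atm), 10% Pd/C, EtOAc/MeOH, rt, monitored closely
Reagents that add atoms: none
Why: Catalytic hydrogenolysis of the two aryl benzyl ethers under neutral conditions should be faster than cleavage of the benzylic C–O bonds at C2 and at the carbinol.

**Compound list**

1 | (S)-4-benzyloxazolidin-2-one | O=C1OC[C@H](Cc2ccccc2)N1 | starting material
2 | chloroacetyl chloride | ClCC(Cl)=O | starting material
3 | (4S)-4-benzyl-3-(chloroacetyl)-1,3-oxazolidin-2-one | O=C(CCl)N1C(=O)OC[C@@H]1Cc1ccccc1 | intermediate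
4 | 4-iodo-2-methoxyphenol | COc1cc(I)ccc1O | starting material
5 | (4S)-4-benzyl-3-[(4-iodo-2-methoxyphenoxy)acetyl]-1,3-oxazolidin-2-one | COc1cc(I)ccc1OCC(=O)N1C(=O)OC[C@@H]1Cc1ccccc1 | intermediate
6 | 4-(benzyloxy)-3-methoxybenzaldehyde | COc1cc(C=O)ccc1OCc1ccccc1 | starting material
7 | dibutylboron Z-enolate of 5 | COc1cc(I)ccc1O\C=C(/OB(CCCC)CCCC)N1C(=O)OC[C@@H]1Cc1ccccc1 | intermediate
8 | glycolate aldol adduct, (2S,3R) | COc1cc(I)ccc1O[C@@H]([C@H](O)c1ccc(OCc2ccccc2)c(OC)c1)C(=O)N1C(=O)OC[C@@H]1Cc1ccccc1 | intermediate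
9 | (1R,2R)-1-[4-(benzyloxy)-3-methoxyphenyl]-2-(4-iodo-2-methoxyphenoxy)propane-1,3-diol | COc1cc(I)ccc1O[C@@H]([C@H](O)c1ccc(OCc2ccccc2)c(OC)c1)CO | intermediate
10 | bis(tert-butyldimethylsilyl) ether of 9 | COc1cc(I)ccc1O[C@@H]([C@H](O[Si](C)(C)C(C)(C)C)c1ccc(OCc2ccccc2)c(OC)c1)CO[Si](C)(C)C(C)(C)C | intermediate
11 | (E)-but-2-enoyl chloride | C/C=C/C(Cl)=O | starting material
12 | (4S)-4-benzyl-3-[(2E)-but-2-enoyl]-1,3-oxazolidin-2-one | C/C=C/C(=O)N1C(=O)OC[C@@H]1Cc1ccccc1 | intermediate
13 | dibutylboron Z(O)-dienolate of 12 | C=C\C=C(/OB(CCCC)CCCC)N1C(=O)OC[C@@H]1Cc1ccccc1 | intermediate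
14 | deconjugative aldol adduct, (2S,3S) | C=C[C@@H]([C@H](O)c1ccc(OCc2ccccc2)c(OC)c1)C(=O)N1C(=O)OC[C@@H]1Cc1ccccc1 | intermediate
15 | (1S,2R)-1-[4-(benzyloxy)-3-methoxyphenyl]-2-ethenylpropane-1,3-diol | C=C[C@@H]([C@H](O)c1ccc(OCc2ccccc2)c(OC)c1)CO | intermediate
16 | acryloyl chloride | C=CC(Cl)=O | starting material
17 | (2R,3S)-3-[4-(benzyloxy)-3-methoxyphenyl]-2-ethenyl-3-hydroxypropyl prop-2-enoate | C=C[C@@H]([C@H](O)c1ccc(OCc2ccccc2)c(OC)c1)COC(=O)C=C | intermediate
18 | (5R)-5-[(S)-[4-(benzyloxy)-3-methoxyphenyl](hydroxy)methyl]-5,6-dihydro-2H-pyran-2-one | O=C1OC[C@H]([C@H](O)c2ccc(OCc3ccccc3)c(OC)c2)C=C1 | intermediate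
19 | tert-butyl diazoacetate | CC(C)(C)OC(=O)C=[N+]=[N-] | starting material
20 | tert-butyl ester of the carboxymethyl ether of 18 | O=C1OC[C@H]([C@H](OCC(=O)OC(C)(C)C)c2ccc(OCc3ccccc3)c(OC)c2)C=C1 | intermediate
21 | trimethylsilyl ester corresponding to 20 | O=C1OC[C@H]([C@H](OCC(=O)O[Si](C)(C)C)c2ccc(OCc3ccccc3)c(OC)c2)C=C1 | intermediate
22 | carboxymethyl ether acid (key-step precursor) | O=C1OC[C@H]([C@H](OCC(=O)O)c2ccc(OCc3ccccc3)c(OC)c2)C=C1 | intermediate
23 | (3S,3aR,7aR)-3-[4-(benzyloxy)-3-methoxyphenyl]tetrahydro-1H-furo[3,4-c]pyran-6(4H)-one | O=C1OC[C@@H]2[C@@H](c3ccc(OCc4ccccc4)c(OC)c3)OC[C@@H]2C1 | intermediate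
24 | lithium 2-[(3R,4R,5S)-5-[4-(benzyloxy)-3-methoxyphenyl]-4-(hydroxymethyl)oxolan-3-yl]acetate | [Li+].[O-]C(=O)C[C@H]1CO[C@H](c2ccc(OCc3ccccc3)c(OC)c2)[C@H]1CO | intermediate
25 | silyl ether silyl ester of the hydroxy acid | CC(C)(C)[Si](C)(C)OC(=O)C[C@H]1CO[C@H](c2ccc(OCc3ccccc3)c(OC)c2)[C@H]1CO[Si](C)(C)C(C)(C)C | intermediate
26 | 2-[(3R,4R,5S)-5-[4-(benzyloxy)-3-methoxyphenyl]-4-{[(tert-butyldimethylsilyl)oxy]methyl}oxolan-3-yl]acetic acid | OC(=O)C[C@H]1CO[C@H](c2ccc(OCc3ccccc3)c(OC)c2)[C@H]1CO[Si](C)(C)C(C)(C)C | intermediate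
27 | N-hydroxyphthalimide ester of 26 | O=C(C[C@H]1CO[C@H](c2ccc(OCc3ccccc3)c(OC)c2)[C@H]1CO[Si](C)(C)C(C)(C)C)ON1C(=O)c2ccccc2C1=O | intermediate
28 | tris(TBS) bis(benzyl) protected target | COc1cc([C@@H](O[Si](C)(C)C(C)(C)C)[C@@H](CO[Si](C)(C)C(C)(C)C)Oc2ccc(C[C@H]3CO[C@H](c4ccc(OCc5ccccc5)c(OC)c4)[C@H]3CO[Si](C)(C)C(C)(C)C)cc2OC)ccc1OCc1ccccc1 | intermediate
29 | bis(benzyl) protected target | COc1cc([C@@H](O)[C@@H](CO)Oc2ccc(C[C@H]3CO[C@H](c4ccc(OCc5ccccc5)c(OC)c4)[C@H]3CO)cc2OC)ccc1OCc1ccccc1 | intermediate
30 | CNP0158473.2 | COc1cc([C@@H](O)[C@@H](CO)Oc2ccc(C[C@H]3CO[C@H](c4ccc(O)c(OC)c4)[C@H]3CO)cc2OC)ccc1O | target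

**Summary**

Total step count: 17. Longest linear sequence: 12 steps (steps 6 to 17); the aryl iodide branch (steps 1 to 5) joins at step 15.

Steps most likely to fail:

1. Step 13 (key step). The alkoxymethyl radical may be quenched by hydrogen-atom abstraction before ring closure, may fragment at the C2–O bond, or the photocatalyst may oxidise the electron-rich arene instead of the carboxylate. Fallback: generate the same radical reductively. Acid 22 would be condensed with N-hydroxyphthalimide (DIC, DMAP cat., CH2Cl2) to the redox-active N-hydroxyphthalimide ester F1. Irradiation of F1 with Ru(bpy)3Cl2, Hantzsch ester and iPr2NEt under blue light (reductive decarboxylative Giese cyclisation, no strong photo-oxidant present) should then return to 23.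

2. Step 15. Protodecarboxylation or dimerisation of the primary radical and homocoupling of the aryl iodide may outrun cross-coupling, and the in situ activation of the acid may be incomplete. Fallback: replace the cross-electrophile manifold by an organozinc coupling. Iodide 10 would be converted by iodine–magnesium exchange (iPrMgCl·LiCl, THF, 0 °C) and ZnCl2 into the arylzinc chloride F2. The separately prepared and isolated ester 27 (from 26, DIC, N-hydroxyphthalimide) would be coupled with F2 under decarboxylative Negishi conditions (NiCl2(dme), 4,4′-di-tert-butyl-2,2′-bipyridine, THF/DMF, rt), returning to 28.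

3. Step 12. The silyl triflate may ionise the electron-rich benzylic C2–O bond (loss of the carboxymethyl ether or epimerisation at C2) before the tert-butyl ester is cleaved. Fallback: unmask the acid through a π-allyl pathway. Allyl diazoacetate F3 would be made from allyl bromoacetate with N,N′-ditosylhydrazine and DBU, and inserted into the hydroxyl of 18 with Rh2(OAc)4 to give the allyl ester F4. Deallylation of F4 with Pd(PPh3)4 and N-methylaniline in THF under neutral conditions should return to 22.

Further compounds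
F1 | step 13 | N-hydroxyphthalimide ester of 22 | O=C1OC[C@H]([C@H](OCC(=O)ON2C(=O)c3ccccc3C2=O)c2ccc(OCc3ccccc3)c(OC)c2)C=C1
F2 | step 15 | arylzinc chloride derived from 10 | COc1cc([Zn]Cl)ccc1O[C@@H]([C@H](O[Si](C)(C)C(C)(C)C)c1ccc(OCc2ccccc2)c(OC)c1)CO[Si](C)(C)C(C)(C)C
F3 | step 12 | allyl diazoacetate | C=CCOC(=O)C=[N+]=[N-]
F4 | step 12 | allyl ester of the carboxymethyl ether of 18 | O=C1OC[C@H]([C@H](OCC(=O)OCC=C)c2ccc(OCc3ccccc3)c(OC)c2)C=C1
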